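**Plan**
- Cuts, with the acid numbered from the carboxyl carbon C1 to the chain end C20: C14=C15 (Julia–Kocienski), C12=C13 (Wittig), C6–C7 (Wittig, then diimide), then in one operation the ring O–C3 and C1–C2 bonds, and last the C5–OO and C3–C4 bonds.
- Enabling feature: C3 of the 1,2-dioxolane carries a peroxide oxygen and the C2 methylene bonded to C1, which is what a hydroperoxide oxygen and CO leave on a C2=C3 1,1-disubstituted alkene; C5 holds the other peroxide oxygen on a fully substituted carbon.
- Forward: (R)-2-methylglycidol becomes a methallyl-substituted epoxide and then the tertiary hydroperoxide; the 1,2-dioxolane, the only ring, closes together with the acetate arm; the chain is then joined from C6 outwards (C6–C7, C12=C13, C14=C15) and the ester is hydrolysed.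
- Stereochemistry: C5 from the chiral pool through epoxide perhydrolysis with inversion; C3 in the ring closure, under the chiral ligand on palladium; 12E from a stabilised ylide, 14E from the Julia–Kocienski step, 17Z from (Z)-hex-3-en-1-ol.

Key step: step 5

Remark: the enantiomer of the bis(oxazoline) ligand that gives the drawn configuration at C3 is used in step 5.

Step 1
Reactants: 1 (R)-2-methylglycidol
Product: 2 [(2S)-2-methyloxiran-2-yl]methyl 4-methylbenzenesulfonate
Conditions: TsCl, Et3N, DMAP (cat.), CH2Cl2, 0 °C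
Reagents that add atoms: 4-methylbenzenesulfonyl chloride, Cc1ccc(cc1)S(Cl)(=O)=O
Why: Tosylation of the primary alcohol prepares the hydroxymethyl arm as the electrophile of the later oxirane closure without touching the quaternary centre, whose descriptor changes from R to S only because the sulfonate arm now outranks the ring CH2.

Step 2
Reactants: 2 [(2S)-2-methyloxiran-2-yl]methyl 4-methylbenzenesulfonate, 3 isopropenylmagnesium bromide
Product: 5 (2S)-2-methyl-2-(2-methylprop-2-en-1-yl)oxirane, via hydroxy tosylate 4 (not isolated)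
Conditions: 3 (1.3 equiv), CuI (10 mol%), THF, −40 to −20 °C; aq. NH4Cl; crude 4, K2CO3, MeOH, rt
Reagents that add atoms: none
Why: Copper-catalysed Grignard opening of the oxirane at its unsubstituted carbon (SN2, C3–C4 bond) followed by Williamson-type 3-exo-tet closure of the tertiary alcohol onto the tosylate moves the epoxide to the other arm, and since no bond to the stereocentre is broken its configuration is retained.

Step 3
Reactants: 5 (2S)-2-methyl-2-(2-methylprop-2-en-1-yl)oxirane, 6 hydrogen peroxide
Product: 7 (2R)-2-hydroperoxy-2,4-dimethylpent-4-en-1-ol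
Conditions: anhydrous ethereal H2O2 (5 equiv), H3PMo12O40 (2 mol%), Et2O, 0 °C to rt
Reagents that add atoms: none
Why: Molybdenum-catalysed perhydrolysis of a 2,2-disubstituted epoxide, in which H2O2 opens the acid-activated oxirane at the tertiary carbon in a borderline SN2 process with inversion, sets the future C5 as an (R)-configured tertiary hydroperoxide, and the low temperature keeps the acid away from the methallyl alkene.

Step 4
Reactants: 7 (2R)-2-hydroperoxy-2,4-dimethylpent-4-en-1-ol
Product: 9 tert-butyl{[(2R)-2-hydroperoxy-2,4-dimethylpent-4-en-1-yl]oxy}diphenylsilane, via bis-silyl peroxide 8 (not isolated)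
Conditions: TBDPSCl (2.5 equiv), imidazole (5 equiv), DMF, 0 °C to rt; then MeOH, K2CO3 (0.3 equiv), 0 °C
Reagents that add atoms: tert-butyl(chloro)diphenylsilane, CC(C)(C)[Si](Cl)(c1ccccc1)c1ccccc1
Why: Because the hydroperoxide is at least as reactive towards the chlorosilane as the hydroxyl, both are silylated and the Si–OO bond alone is then methanolysed under mild base, a peroxide anion being a far better leaving group than an alkoxide (silyl ether formation and selective silyl peroxide cleavage).

Step 5
Reactants: 9 tert-butyl{[(2R)-2-hydroperoxy-2,4-dimethylpent-4-en-1-yl]oxy}diphenylsilane, 10 carbon monoxide, 11 methanol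
Product: 12 methyl 2-[(3R,5R)-5-{[(tert-butyldiphenylsilyl)oxy]methyl}-3,5-dimethyl-1,2-dioxolan-3-yl]acetate
Conditions: Pd(OCOCF3)2 (5 mol%), Bn-BOXAX [2,2'-bis(4-benzyl-4,5-dihydrooxazol-2-yl)-1,1'-binaphthyl, axis and centres of like configuration] (20 mol%, enantiomer chosen for the 3R centre of 12), p-benzoquinone (4 equiv), CO (1 atm), MeOH, 0 °C to rt
Reagents that add atoms: none
Why: Proposed new method: divalent palladium activates the 1,1-disubstituted alkene, the terminal hydroperoxide oxygen adds to the internal carbon (ring O–C3 bond), and the primary alkylpalladium so formed, whose only β-carbon is quaternary, inserts CO and is cleaved by methanol to the methyl ester (C1–C2 bond) with release of zerovalent palladium, which p-benzoquinone reoxidises. The closest known reaction types are the cyclisation of unsaturated hydroperoxides to 1,2-dioxolanes and 1,2-dioxanes with Pd(OAc)2 and p-benzoquinone, which ends by β-hydride loss, and the enantioselective domino oxypalladation–methoxycarbonylation of phenols bearing a 1,1-disubstituted alkene with Pd(OCOCF3)2, a BOXAX ligand, p-benzoquinone, CO and methanol; a hydroperoxide has not been used as the oxygen nucleophile under CO. The 1,2-dioxolane, the only ring of the target, closes in the 5-exo-trig mode. The new quaternary centre C3 is fixed by the alkene face that receives oxygen: the C5 centre, whose two carbon substituents are both sp3 and of similar size next to the ring, offers only a weak 1,3-bias, so the face is assigned to the twofold-symmetric bis(oxazoline) ligand on palladium, which is to place the palladium-bearing methylene cis to the C5 methyl group and trans to the silyloxymethyl arm, any C3 epimer being removed by chromatography. The step needs the hydroperoxide as the only nucleophile, carbonylation ahead of any elimination and an intact O–O bond: the silyl ether masks the hydroxyl that would otherwise close a tetrahydrofuran, the 1,1-disubstituted alkene leaves no β-hydrogen and directs oxygen to the more substituted carbon, both peroxide-bearing carbons are fully substituted, and p-benzoquinone in place of a copper salt keeps monovalent copper and HCl, both of which destroy hydroperoxides, out of the flask.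

Step 6
Reactants: 12 methyl 2-[(3R,5R)-5-{[(tert-butyldiphenylsilyl)oxy]methyl}-3,5-dimethyl-1,2-dioxolan-3-yl]acetate
Product: 13 methyl 2-[(3R,5R)-5-(hydroxymethyl)-3,5-dimethyl-1,2-dioxolan-3-yl]acetate
Conditions: Bu4NF (1.5 equiv), AcOH (1.5 equiv), THF, 0 °C to rt
Reagents that add atoms: none
Why: Fluoride-induced desilylation buffered with acetic acid frees the primary alcohol without exposing the β-peroxy ester to strong base, and the ring cannot undergo Kornblum–DeLaMare cleavage because neither peroxide carbon bears a hydrogen.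

Step 7
Reactants: 13 methyl 2-[(3R,5R)-5-(hydroxymethyl)-3,5-dimethyl-1,2-dioxolan-3-yl]acetate
Product: 14 methyl 2-[(3R,5R)-5-formyl-3,5-dimethyl-1,2-dioxolan-3-yl]acetate
Conditions: Dess–Martin periodinane (1.3 equiv), NaHCO3, CH2Cl2, 0 °C to rt
Reagents that add atoms: none
Why: Dess–Martin oxidation under buffered, non-reducing conditions gives the C6 aldehyde on a quaternary carbon, which can neither epimerise nor eliminate.

Step 8
Reactants: 15 6-bromohexan-1-ol
Product: 16 (6-hydroxyhexyl)triphenylphosphonium bromide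
Conditions: PPh3, MeCN, reflux
Reagents that add atoms: triphenylphosphine, c1ccc(cc1)P(c1ccccc1)c1ccccc1
Why: SN2 quaternisation of triphenylphosphine by the primary bromide gives the phosphonium salt that carries C7 to C12.

Step 9
Reactants: 14 methyl 2-[(3R,5R)-5-formyl-3,5-dimethyl-1,2-dioxolan-3-yl]acetate, 16 (6-hydroxyhexyl)triphenylphosphonium bromide
Product: 18 methyl 2-[(3R,5R)-5-[(1Z)-7-hydroxyhept-1-en-1-yl]-3,5-dimethyl-1,2-dioxolan-3-yl]acetate, via alkoxide ylide 17 (not isolated)
Conditions: 16 (1.5 equiv), NaN(SiMe3)2 (3.0 equiv), THF, −78 to 0 °C; then 14, −78 to −20 °C; aq. NH4Cl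
Reagents that add atoms: none
Why: Wittig olefination with a non-stabilised ylide whose hydroxyl is carried as the sodium alkoxide joins C6 to C7, the addition to the aldehyde at −78 °C being faster than attack on the methyl ester or on the hindered di-tertiary peroxide, and the alkene geometry is of no consequence because the double bond is reduced next.

Step 10
Reactants: 18 methyl 2-[(3R,5R)-5-[(1Z)-7-hydroxyhept-1-en-1-yl]-3,5-dimethyl-1,2-dioxolan-3-yl]acetate
Product: 19 methyl 2-[(3R,5S)-5-(7-hydroxyheptyl)-3,5-dimethyl-1,2-dioxolan-3-yl]acetate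
Conditions: KO2CN=NCO2K (10 equiv), AcOH (20 equiv), MeOH, 0 °C to rt
Reagents that add atoms: none
Why: Diimide reduction delivers H2 to the non-polar C=C bond in a concerted syn transfer and leaves the O–O bond, the ester and both stereocentres untouched, where catalytic hydrogenation would cleave the peroxide (the C5 descriptor becomes S by substituent ranking only).

Step 11
Reactants: 19 methyl 2-[(3R,5S)-5-(7-hydroxyheptyl)-3,5-dimethyl-1,2-dioxolan-3-yl]acetate
Product: 20 methyl 2-[(3R,5S)-3,5-dimethyl-5-(7-oxoheptyl)-1,2-dioxolan-3-yl]acetate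
Conditions: Dess–Martin periodinane (1.3 equiv), NaHCO3, CH2Cl2, 0 °C to rt
Reagents that add atoms: none
Why: Dess–Martin oxidation of the unhindered primary alcohol gives the C12 aldehyde under conditions already shown in step 7 to spare the peroxide and the ester.

Step 12
Reactants: 20 methyl 2-[(3R,5S)-3,5-dimethyl-5-(7-oxoheptyl)-1,2-dioxolan-3-yl]acetate, 21 (triphenylphosphoranylidene)acetaldehyde
Product: 22 methyl 2-[(3R,5S)-3,5-dimethyl-5-[(7E)-9-oxonon-7-en-1-yl]-1,2-dioxolan-3-yl]acetate
Conditions: 21 (1.5 equiv), toluene, 60 °C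
Reagents that add atoms: none
Why: Wittig olefination with a stabilised formyl ylide under neutral conditions forms C12=C13 with E geometry through the reversible, thermodynamically controlled addition typical of stabilised ylides, and the lower reactivity of the product enal limits a second homologation.

Step 13
Reactants: 23 (3Z)-hex-3-en-1-ol
Product: 24 5-{[(3Z)-hex-3-en-1-yl]sulfanyl}-1-phenyl-1H-tetrazole
Conditions: 1-phenyl-1H-tetrazole-5-thiol, PPh3, DIAD, THF, 0 °C to rt
Reagents that add atoms: 1-phenyl-1H-tetrazole-5-thiol, Sc1nnnn1-c1ccccc1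
Why: Mitsunobu thioetherification of the primary alcohol installs the tetrazolyl sulfide without touching the Z-alkene that will become C17=C18.

Step 14
Reactants: 24 5-{[(3Z)-hex-3-en-1-yl]sulfanyl}-1-phenyl-1H-tetrazole, 6 hydrogen peroxide
Product: 25 5-{[(3Z)-hex-3-en-1-yl]sulfonyl}-1-phenyl-1H-tetrazole
Conditions: 30% aq. H2O2 (5 equiv), (NH4)6Mo7O24·4H2O (10 mol%), EtOH, 0 °C to rt
Reagents that add atoms: none
Why: Molybdate-catalysed oxidation of the sulfide to the sulfone is much faster than epoxidation of an isolated, unactivated Z-alkene.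

Step 15
Reactants: 22 methyl 2-[(3R,5S)-3,5-dimethyl-5-[(7E)-9-oxonon-7-en-1-yl]-1,2-dioxolan-3-yl]acetate, 25 5-{[(3Z)-hex-3-en-1-yl]sulfonyl}-1-phenyl-1H-tetrazole
Product: 27 methyl 2-[(3R,5S)-3,5-dimethyl-5-[(7E,9E,12Z)-pentadeca-7,9,12-trien-1-yl]-1,2-dioxolan-3-yl]acetate, via potassium sulfonyl carbanion 26 (not isolated)
Conditions: 25 (1.3 equiv), KN(SiMe3)2 (1.25 equiv), DME, −78 °C; then 22, −78 °C to rt
Reagents that add atoms: none
Why: Julia–Kocienski olefination, in which the preformed sulfonyl carbanion adds to the enal and Smiles rearrangement with loss of SO2 and tetrazololate forms C14=C15, gives the E-alkene with a 1-phenyltetrazolyl sulfone and a potassium base in DME, and the anion is consumed by the aldehyde before it can enolise the β-peroxy ester or attack the O–O bond.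

Step 16
Reactants: 27 methyl 2-[(3R,5S)-3,5-dimethyl-5-[(7E,9E,12Z)-pentadeca-7,9,12-trien-1-yl]-1,2-dioxolan-3-yl]acetate
Product: 28 2-[(3R,5S)-3,5-dimethyl-5-[(7E,9E,12Z)-pentadeca-7,9,12-trien-1-yl]-1,2-dioxolan-3-yl]acetic acid
Conditions: LiOH·H2O (3 equiv), THF/H2O, 0 °C to rt; then 1 M HCl to pH 3
Reagents that add atoms: lithium hydroxide, [Li+].[OH-]
Why: Saponification of the methyl ester with lithium hydroxide at low temperature spares the di-tertiary peroxide and the skipped triene, the carboxylate once formed being protected against enolisation and ring opening.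

**Compound list**
1 | (R)-2-methylglycidol, [(2R)-2-methyloxiran-2-yl]methanol | OC[C@]1(C)CO1 | starting material
2 | [(2S)-2-methyloxiran-2-yl]methyl 4-methylbenzenesulfonate | Cc1ccc(cc1)S(=O)(=O)OC[C@]1(C)CO1 | intermediate
3 | isopropenylmagnesium bromide | CC(=C)[Mg]Br | starting material
4 | (2S)-2-hydroxy-2,4-dimethylpent-4-en-1-yl 4-methylbenzenesulfonate (hydroxy tosylate, not isolated) | Cc1ccc(cc1)S(=O)(=O)OC[C@](O)(C)CC(C)=C | intermediate
5 | (2S)-2-methyl-2-(2-methylprop-2-en-1-yl)oxirane | C=C(C)C[C@@]1(C)CO1 | intermediate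
6 | hydrogen peroxide | OO | starting material
7 | (2R)-2-hydroperoxy-2,4-dimethylpent-4-en-1-ol | OC[C@@](OO)(C)CC(C)=C | intermediate
8 | tert-butyl{[(2R)-2-{[tert-butyl(diphenyl)silyl]peroxy}-2,4-dimethylpent-4-en-1-yl]oxy}diphenylsilane (bis-silyl peroxide, not isolated) | CC(C)(C)[Si](c1ccccc1)(c1ccccc1)OC[C@@](OO[Si](c1ccccc1)(c1ccccc1)C(C)(C)C)(C)CC(C)=C | intermediate
9 | tert-butyl{[(2R)-2-hydroperoxy-2,4-dimethylpent-4-en-1-yl]oxy}diphenylsilane | CC(C)(C)[Si](c1ccccc1)(c1ccccc1)OC[C@@](OO)(C)CC(C)=C | intermediate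
10 | carbon monoxide | [C-]#[O+] | starting material
11 | methanol | CO | starting material
12 | methyl 2-[(3R,5R)-5-{[(tert-butyldiphenylsilyl)oxy]methyl}-3,5-dimethyl-1,2-dioxolan-3-yl]acetate | CC(C)(C)[Si](c1ccccc1)(c1ccccc1)OC[C@@]1(C)C[C@](C)(CC(=O)OC)OO1 | intermediate
13 | methyl 2-[(3R,5R)-5-(hydroxymethyl)-3,5-dimethyl-1,2-dioxolan-3-yl]acetate | OC[C@@]1(C)C[C@](C)(CC(=O)OC)OO1 | intermediate
14 | methyl 2-[(3R,5R)-5-formyl-3,5-dimethyl-1,2-dioxolan-3-yl]acetate | O=C[C@@]1(C)C[C@](C)(CC(=O)OC)OO1 | intermediate
15 | 6-bromohexan-1-ol | OCCCCCCBr | starting material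
16 | (6-hydroxyhexyl)triphenylphosphonium bromide | OCCCCCC[P+](c1ccccc1)(c1ccccc1)c1ccccc1.[Br-] | intermediate
17 | sodium 6-(triphenylphosphoranylidene)hexan-1-olate (alkoxide ylide, not isolated) | [Na+].[O-]CCCCCC=P(c1ccccc1)(c1ccccc1)c1ccccc1 | intermediate
18 | methyl 2-[(3R,5R)-5-[(1Z)-7-hydroxyhept-1-en-1-yl]-3,5-dimethyl-1,2-dioxolan-3-yl]acetate | OCCCCC/C=C\[C@@]1(C)C[C@](C)(CC(=O)OC)OO1 | intermediate
19 | methyl 2-[(3R,5S)-5-(7-hydroxyheptyl)-3,5-dimethyl-1,2-dioxolan-3-yl]acetate | OCCCCCCC[C@@]1(C)C[C@](C)(CC(=O)OC)OO1 | intermediate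
20 | methyl 2-[(3R,5S)-3,5-dimethyl-5-(7-oxoheptyl)-1,2-dioxolan-3-yl]acetate | O=CCCCCCC[C@@]1(C)C[C@](C)(CC(=O)OC)OO1 | intermediate
21 | (triphenylphosphoranylidene)acetaldehyde | O=CC=P(c1ccccc1)(c1ccccc1)c1ccccc1 | starting material
22 | methyl 2-[(3R,5S)-3,5-dimethyl-5-[(7E)-9-oxonon-7-en-1-yl]-1,2-dioxolan-3-yl]acetate | O=C/C=C/CCCCCC[C@@]1(C)C[C@](C)(CC(=O)OC)OO1 | intermediate
23 | (3Z)-hex-3-en-1-ol | CC/C=C\CCO | starting material
24 | 5-{[(3Z)-hex-3-en-1-yl]sulfanyl}-1-phenyl-1H-tetrazole | CC/C=C\CCSc1nnnn1-c1ccccc1 | intermediate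
25 | 5-{[(3Z)-hex-3-en-1-yl]sulfonyl}-1-phenyl-1H-tetrazole | CC/C=C\CCS(=O)(=O)c1nnnn1-c1ccccc1 | intermediate
26 | potassium (3Z)-1-[(1-phenyl-1H-tetrazol-5-yl)sulfonyl]hex-3-en-1-ide (sulfonyl carbanion, not isolated) | [K+].CC/C=C\C[CH-]S(=O)(=O)c1nnnn1-c1ccccc1 | intermediate
27 | methyl 2-[(3R,5S)-3,5-dimethyl-5-[(7E,9E,12Z)-pentadeca-7,9,12-trien-1-yl]-1,2-dioxolan-3-yl]acetate | CC/C=C\C/C=C/C=C/CCCCCC[C@@]1(C)C[C@](C)(CC(=O)OC)OO1 | intermediate
28 | 2-[(3R,5S)-3,5-dimethyl-5-[(7E,9E,12Z)-pentadeca-7,9,12-trien-1-yl]-1,2-dioxolan-3-yl]acetic acid | CC/C=C\C/C=C/C=C/CCCCCC[C@@]1(C)C[C@](C)(CC(=O)O)OO1 | target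

**Step count**
Total: 16 steps. Longest linear sequence: 13 steps (steps 1–7, 9–12, 15 and 16).

**Steps most likely to fail**

Step 5. The alkene may be attacked on both faces, so that much of the C3 epimer forms. Zerovalent palladium may also cleave the O–O bond, or use the hydroperoxide as its oxidant, before p-benzoquinone intercepts it, and reversal of the peroxypalladation may outrun CO insertion. The fallback uses the established peroxycarbenium route to 1,2-dioxolane-3-acetates and sets out from 9. Ozonolysis of the 1,1-disubstituted alkene (O3, CH2Cl2, −78 °C; Me2S, which reduces the ozonide far faster than the tertiary hydroperoxide) gives the methyl ketone in its ring-closed peroxyhemiketal form, (5R)-5-{[(tert-butyldiphenylsilyl)oxy]methyl}-3,5-dimethyl-1,2-dioxolan-3-ol F1. Methanol with catalytic TsOH converts it into the peroxyketal tert-butyl{[(3R)-5-methoxy-3,5-dimethyl-1,2-dioxolan-3-yl]methoxy}diphenylsilane F2. TiCl4 in CH2Cl2 at −78 °C ionises F2 to the dioxolanyl cation, which is captured by tert-butyl[(1-methoxyethenyl)oxy]dimethylsilane. The route is rejoined at 12, from which any C3 epimer is removed by chromatography.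

Step 3. The acid-promoted opening may pass partly through a tertiary carbocation, so that H2O2 is taken up without clean inversion and configurational purity at C5 is lost; the acid may also add the new hydroperoxide to the methallyl alkene. No other stereospecific entry to this tertiary hydroperoxide is as short, so the fallback restores purity by resolution and sets out from 13. Esterification with (R)-2-methoxy-2-phenylacetic acid (DCC, DMAP cat., CH2Cl2) gives [(3R,5R)-5-(2-methoxy-2-oxoethyl)-3,5-dimethyl-1,2-dioxolan-3-yl]methyl (2R)-2-methoxy-2-phenylacetate F3 and, from any material of the mirror-image series, its (3S,5S)-configured diastereomer F4. After separation by chromatography or crystallisation, methanolysis of F3 (K2CO3, MeOH, 0 °C) returns the route to 13.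

Step 9. The basic ylide may add to the α-peroxy aldehyde and trigger C–C cleavage with heterolysis of the O–O bond (Grob-type fragmentation), or the alkoxide may transesterify or enolise the β-peroxy ester. The fallback keeps basic reagents away from the peroxide-bearing carbon and sets out from 14. A neutral Wittig reaction with the stabilised ylide 21 (toluene, 60 °C) gives methyl 2-[(3R,5R)-3,5-dimethyl-5-[(1E)-3-oxoprop-1-en-1-yl]-1,2-dioxolan-3-yl]acetate F5. Its remote aldehyde is then olefinated with the ylide from (4-hydroxybutyl)triphenylphosphonium bromide (NaN(SiMe3)2, THF, −78 °C) to give methyl 2-[(3R,5R)-5-[(1E,3Z)-7-hydroxyhepta-1,3-dien-1-yl]-3,5-dimethyl-1,2-dioxolan-3-yl]acetate F6. Excess diimide (KO2CN=NCO2K, AcOH, MeOH) saturates both double bonds and the route is rejoined at 19.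

**Further compounds**
F1 | step 5 | (5R)-5-{[(tert-butyldiphenylsilyl)oxy]methyl}-3,5-dimethyl-1,2-dioxolan-3-ol (both C3 epimers) | CC(C)(C)[Si](c1ccccc1)(c1ccccc1)OC[C@@]1(C)CC(C)(O)OO1
F2 | step 5 | tert-butyl{[(3R)-5-methoxy-3,5-dimethyl-1,2-dioxolan-3-yl]methoxy}diphenylsilane (both C5 epimers) | CC(C)(C)[Si](c1ccccc1)(c1ccccc1)OC[C@@]1(C)CC(C)(OC)OO1
F3 | step 3 | [(3R,5R)-5-(2-methoxy-2-oxoethyl)-3,5-dimethyl-1,2-dioxolan-3-yl]methyl (2R)-2-methoxy-2-phenylacetate | CO[C@@H](C(=O)OC[C@@]1(C)C[C@](C)(CC(=O)OC)OO1)c1ccccc1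
F4 | step 3 | [(3S,5S)-5-(2-methoxy-2-oxoethyl)-3,5-dimethyl-1,2-dioxolan-3-yl]methyl (2R)-2-methoxy-2-phenylacetate | CO[C@@H](C(=O)OC[C@]1(C)C[C@@](C)(CC(=O)OC)OO1)c1ccccc1
F5 | step 9 | methyl 2-[(3R,5R)-3,5-dimethyl-5-[(1E)-3-oxoprop-1-en-1-yl]-1,2-dioxolan-3-yl]acetate | O=C/C=C/[C@@]1(C)C[C@](C)(CC(=O)OC)OO1
F6 | step 9 | methyl 2-[(3R,5R)-5-[(1E,3Z)-7-hydroxyhepta-1,3-dien-1-yl]-3,5-dimethyl-1,2-dioxolan-3-yl]acetate | OCCC/C=C\C=C\[C@@]1(C)C[C@](C)(CC(=O)OC)OO1
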